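**Retrosynthetic overview**
1. Chain: both benzylic C–C bonds are cut, so 1 (1,12-dibromododecane) and two molecules of 2 (3,5-dimethoxybenzyl bromide) give, through di-Grignard reagent 3, the symmetric tetramethyl ether 4 and then bis-resorcinol 5.
2. Desymmetrisation: one resorcinol ring of 5 is oxidised to the 2-hydroxy-1,4-benzoquinone 6 (ring B).
3. Key disconnection: the diaryl ether C–O bond. The ring A phenol of 6 displaces the activated quinone oxygen (sulfonate 7) and closes the 21-membered ring as aryloxyquinone 8.
4. 8 is reduced in the same flask to the hydroquinone, target 9.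
5. Ring order: both benzene rings are bought; the macrocycle is the only ring formed, and it is formed last.

Assumption 1: the target SMILES has no stereocentre and the 21-membered ring is conformationally mobile, so the compound is achiral and no stereocontrol is needed.
Assumption 2: the biogenesis is taken to be oxygenation of one ring of the C14-linked bis-resorcinol to a 2-hydroxy-1,4-benzoquinone, ether closure by a phenol of the other ring at the hydroxyl-bearing quinone carbon with loss of water, then reduction of the quinone.

**Route**

Step 1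
Reactants: 1 1,12-dibromododecane; 2 3,5-dimethoxybenzyl bromide (first of two molecules)
Product: 4 1,14-bis(3,5-dimethoxyphenyl)tetradecane, via di-Grignard reagent 3 (not isolated)
Conditions: Mg (2.5 equiv), THF, reflux; then 2 (2.2 equiv in all), Li2CuCl4 (5 mol%), THF, −20 °C to rt
Reagents that add atoms: 3,5-dimethoxybenzyl bromide (second molecule of 2, which supplies the second aryl-CH2 unit), COc1cc(CBr)cc(OC)c1
Why: Primary alkyl Grignard reagents couple with benzylic bromides under Li2CuCl4 catalysis (Kochi-type copper-catalysed sp3–sp3 cross-coupling), so each C–Mg end of the di-Grignard reagent takes up one molecule of 2 and the twofold coupling gives the C14 linker in one operation; no stereocentre is formed.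

Step 2
Reactants: 4 1,14-bis(3,5-dimethoxyphenyl)tetradecane
Product: 5 5,5'-(tetradecane-1,14-diyl)bis(benzene-1,3-diol)
Conditions: BBr3 (6 equiv), CH2Cl2, −78 °C to rt; MeOH, then H2O
Reagents that add atoms: none
Why: BBr3 cleaves all four aryl methyl ethers by Lewis-acid activation and bromide attack at methyl (standard aryl methyl ether demethylation), and the saturated chain and the arenes are inert.

Step 3
Reactants: 5 5,5'-(tetradecane-1,14-diyl)bis(benzene-1,3-diol)
Product: 6 2-[14-(3,5-dihydroxyphenyl)tetradecyl]-6-hydroxy-1,4-benzoquinone
Conditions: K2[ON(SO3)2] (2.0 equiv), aq. KH2PO4 (pH 6), acetone/H2O, 0 °C, stopped near half conversion; recovered 5 recycled; 6 used at once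
Reagents that add atoms: K2[ON(SO3)2] (dipotassium nitrosodisulfonate), [K+].[K+].[O]N(S(=O)(=O)[O-])S(=O)(=O)[O-]
Why: Teuber oxidation: the nitroxyl radical oxidises a phenol at its free para position, which in a 5-alkylresorcinol is the carbon between the second OH and the alkyl group, so only the 2-hydroxy-6-alkyl-1,4-benzoquinone pattern can form (the same regiochemistry as the oxidation of 3-methoxy-5-alkylphenols to 2-methoxy-6-alkylquinones), and two equivalents limit oxidation to one ring statistically (expected about 35–45%, remainder mostly recovered 5).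

Step 4
Reactants: 6 2-[14-(3,5-dihydroxyphenyl)tetradecyl]-6-hydroxy-1,4-benzoquinone
Product: 9 target macrocycle (21-membered diaryl ether triol), via quinonyl sulfonate 7 (not isolated), via macrocyclic aryloxyquinone 8 (not isolated)
Conditions: 2,4,6-triisopropylbenzenesulfonyl chloride (1.05 equiv), 2,6-lutidine (1.1 equiv), THF, 0 °C; then syringe-pump addition (10 h) to Cs2CO3 (2.5 equiv), MeCN, 45 °C, final 1 mM; then aq. Na2S2O4, EtOAc, rt, under N2
Reagents that add atoms: none
Why: Proposed new method: the 2-hydroxyquinone (pKa about 4) is a vinylogous carboxylic acid, so with one equivalent of a weak base only its oxygen, not the resorcinol OH groups (pKa about 9.5), is sulfonylated to the vinylogous mixed anhydride 7; the two ortho isopropyl groups block attack at sulfur, so the ring A phenoxide formed with Cs2CO3 adds to the sulfonate-bearing quinone carbon (the β-carbon of the enone to the distal carbonyl) and expels sulfonate by addition–elimination to give 8 (both ring A OH groups are equivalent, so only one macrocycle can result), which Na2S2O4 reduces to the hydroquinone 9; the closest known reaction types are the Yamaguchi mixed-anhydride macrolactonisation, the displacement of halide or sulfonate from 2-substituted 1,4-quinones by phenoxides, and the O-arenesulfonylation and displacement of lactam oxygens in nucleobases; no stereocentre is formed.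

**Compound list**
1 | 1,12-dibromododecane | BrCCCCCCCCCCCCBr | starting material
2 | 3,5-dimethoxybenzyl bromide | COc1cc(CBr)cc(OC)c1 | starting material
3 | dodecane-1,12-diylbis(magnesium bromide) | Br[Mg]CCCCCCCCCCCC[Mg]Br | intermediate (not isolated)
4 | 1,14-bis(3,5-dimethoxyphenyl)tetradecane | COc1cc(CCCCCCCCCCCCCCc2cc(OC)cc(OC)c2)cc(OC)c1 | intermediate
5 | 5,5'-(tetradecane-1,14-diyl)bis(benzene-1,3-diol) | Oc1cc(CCCCCCCCCCCCCCc2cc(O)cc(O)c2)cc(O)c1 | intermediate
6 | 2-[14-(3,5-dihydroxyphenyl)tetradecyl]-6-hydroxy-1,4-benzoquinone | O=C1C=C(O)C(=O)C(CCCCCCCCCCCCCCc2cc(O)cc(O)c2)=C1 | intermediate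
7 | 6-[14-(3,5-dihydroxyphenyl)tetradecyl]-1,4-benzoquinon-2-yl 2,4,6-triisopropylbenzenesulfonate | O=C1C=C(OS(=O)(=O)c2c(C(C)C)cc(C(C)C)cc2C(C)C)C(=O)C(CCCCCCCCCCCCCCc3cc(O)cc(O)c3)=C1 | intermediate (not isolated)
8 | macrocyclic aryloxyquinone: quinone form of 9, ring B as 2-aryloxy-6-alkyl-1,4-benzoquinone joined to ring A (3-oxy-5-alkylphenol) by the ether oxygen and the (CH2)14 chain | O=C1C=C2Oc3cc(O)cc(c3)CCCCCCCCCCCCCCC(=C1)C2=O | intermediate (not isolated)
9 | target: 21-membered macrocycle, ring A = 5-alkylresorcinol with one oxygen as the ether oxygen, ring B = 2-aryloxy-6-alkylbenzene-1,4-diol, the two alkyl positions joined by an unbranched (CH2)14 chain; achiral | Oc1cc2cc(c1)Oc1cc(O)cc(c1O)CCCCCCCCCCCCCC2 | target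

**Totals**
Total steps: 4. Longest linear sequence: 4 steps (1 → 4 → 5 → 6 → 9).

**Three steps most likely to fail, with fallbacks**

Step 4 (macrocyclisation) is the riskiest. The sulfonylation may not stay on the quinone oxygen, the ambident resorcinolate may attack through carbon or transfer an electron to the quinone, and oligomers may form. Fallback: starting from 6, the hydroxyquinone is turned into an isolable vinylogous acid chloride, 2-chloro-6-[14-(3,5-dihydroxyphenyl)tetradecyl]-1,4-benzoquinone F1, with oxalyl chloride and catalytic DMF in CH2Cl2/THF at 0 °C. Any aryl oxalate formed on ring A is cleaved in the aqueous NaHCO3 work-up. F1 is purified and then added slowly to Cs2CO3 in MeCN at 1 mM; phenoxide displacement of chloride from a 2-chloroquinone is established chemistry, and chloride cannot be transferred to ring A. This gives 8, where the fallback rejoins the route before the Na2S2O4 reduction to 9.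

Step 3 (one-ring oxidation) is next. The yield is capped statistically, the three polar products may be hard to separate, and a 2-hydroxyquinone with two free ring positions can self-condense. Fallback: starting from 3, the desymmetrisation is moved to the C–C coupling. The di-Grignard reagent is coupled under Li2CuCl4 catalysis with a 1:1 mixture of 2 and commercial 3,5-bis(benzyloxy)benzyl bromide (BrCc1cc(OCc2ccccc2)cc(OCc2ccccc2)c1). The three non-polar products are separated on silica. The cross-product, 1-[3,5-bis(benzyloxy)phenyl]-14-(3,5-dimethoxyphenyl)tetradecane F2, is carried on. The symmetric tetramethyl ether 4 formed alongside it goes into step 2, and the third product, 1,14-bis[3,5-bis(benzyloxy)phenyl]tetradecane F3, is hydrogenolysed (H2, Pd/C) to 5, so nothing is wasted. F2 is hydrogenolysed (H2, Pd/C, EtOAc/EtOH) to 5-[14-(3,5-dimethoxyphenyl)tetradecyl]benzene-1,3-diol F4. Only one ring of F4 carries free phenols, so excess K2[ON(SO3)2] can drive the oxidation to completion, giving 2-[14-(3,5-dimethoxyphenyl)tetradecyl]-6-hydroxy-1,4-benzoquinone F5. BBr3 (CH2Cl2, −78 to 0 °C, buffered quench) then frees ring A, with the hydroxyquinone carried as its boron chelate; this demethylation next to a quinone is itself a risk. The fallback rejoins the route at 6.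

Step 1 (twofold Grignard coupling) is third. Di-Grignard formation can suffer Wurtz coupling, and the benzyl bromide can homocouple. Fallback: starting from 2, no organomagnesium reagent is used. Two equivalents of 2 are coupled with commercial dodeca-1,11-diyne (C#CCCCCCCCCC#C) using CuI (10 mol%) and Cs2CO3 in MeCN at 40 °C (copper-acetylide sp–sp3 benzylation) to give 1,14-bis(3,5-dimethoxyphenyl)tetradeca-2,12-diyne F6. Any allene isomer formed under base converges in the next operation. Hydrogenation (H2, Pd/C, EtOAc) saturates the chain and rejoins the route at 4.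

**Further compounds**
F1 | step 4 | 2-chloro-6-[14-(3,5-dihydroxyphenyl)tetradecyl]-1,4-benzoquinone | O=C1C=C(Cl)C(=O)C(CCCCCCCCCCCCCCc2cc(O)cc(O)c2)=C1
F2 | step 3 | 1-[3,5-bis(benzyloxy)phenyl]-14-(3,5-dimethoxyphenyl)tetradecane | COc1cc(CCCCCCCCCCCCCCc2cc(OCc3ccccc3)cc(OCc3ccccc3)c2)cc(OC)c1
F3 | step 3 | 1,14-bis[3,5-bis(benzyloxy)phenyl]tetradecane | c1ccccc1COc1cc(CCCCCCCCCCCCCCc2cc(OCc3ccccc3)cc(OCc3ccccc3)c2)cc(OCc2ccccc2)c1
F4 | step 3 | 5-[14-(3,5-dimethoxyphenyl)tetradecyl]benzene-1,3-diol | COc1cc(CCCCCCCCCCCCCCc2cc(O)cc(O)c2)cc(OC)c1
F5 | step 3 | 2-[14-(3,5-dimethoxyphenyl)tetradecyl]-6-hydroxy-1,4-benzoquinone | O=C1C=C(O)C(=O)C(CCCCCCCCCCCCCCc2cc(OC)cc(OC)c2)=C1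
F6 | step 1 | 1,14-bis(3,5-dimethoxyphenyl)tetradeca-2,12-diyne | COc1cc(CC#CCCCCCCCCC#CCc2cc(OC)cc(OC)c2)cc(OC)c1
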